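**The vessel.** Seal substrate, reagent and initiator in the vessel, stir, hold the temperature, and read what the beta run left.

| setting | beta | midnight | autumn |
|---|---|---|---|
| substrate | 1.2 M | 0.80 M | 0.80 M |
| reagent | 0.80 M | 0.800 M | 0.800 M |
| initiator | 8 mM | 8.0 mM | 8.0 mM |
| remark | run made earlier |  |  |
| time |  | 4.0 h | 6.0 h |

beta run (percent of the substrate charged)

| time / min | over-reaction product / % | target / % | side product / % | substrate / % |
|---|---|---|---|---|
| 6.00 | 0 | 1.8 | 0.4 | 96.7 |
| 8.00 | 0 | 0.8 | 0.9 | 99.2 |
| 12.0 | 0 | 1.5 | 0.3 | 95.4 |
| 20.0 | 1.1 | 0 | 6.1 | 94.6 |
| 30.0 | 1.1 | 1.9 | 8.6 | 88.3 |
| 50.0 | 2.3 | 1.6 | 15.0 | 82.7 |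
| 80.0 | 4.8 | 1.5 | 24.8 | 69.4 |

(scatter of a reading: 1 percentage point)

- percentages count the substrate that a species holds: one side product counts as two

- which of these there is most of at the end, counted by the substrate in it, midnight (target / side product / substrate / over-reaction product)
- which of these there is most of at the end, counted by the substrate in it, autumn (target / side product / substrate / over-reaction product)
- the largest of these amounts at the end, in percent of the substrate charged, midnight
- the largest of these amounts at the end, in percent of the substrate charged, autumn

**Two exits.** Treat the target as a passage and leave it out of the balance: the last beta reading holds 1.5 %. Suppose it leaves alone into over-reaction product, or with a substrate into side product, which holds two. Side product then gains on over-reaction product in proportion to a, the fraction of the charge still substrate. Take the last beta ratio of these two, divide by the mean a, and scale to the substrate charge of midnight and autumn: 4.07. This g is the side product gained per over-reaction product gained at full charge, a selectivity factor. It carries the scatter of 1 percentage point on a reading of 4.8 %.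

**Two extremes.** Freeze a at the full charge, and side product takes 80.3 % of the turnover. Freeze a at nil, and it takes none. The flask runs between them, so integrate: over-reaction product is ln((1+g)/(1+g·a))/g, and side product is the rest of what has left substrate. Put a at nil in that integral, and it gives 60.1 % side product.

**My reckoning.** Take first-order loss from the beta run, 0.274 h⁻¹. Midnight keeps a = 33.4 % and autumn 19.3 %. Side product comes to 47.8 % at midnight and 55.0 % in autumn, the largest amount in each.

**The forecast.** Reasoning that “first-order behaviour gives about 36% substrate left”, it names side product for midnight at 60 % and side product for autumn at 70 %, higher than my figures.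

**The result.** Midnight ends with side product at 51.0 %, autumn with side product at 54.8 %.

    initiator → 2 initiating radical (k = 3.10 × 10⁻⁴ min⁻¹)
    substrate + initiating radical → capped initiator + first chain carrier (k = 1.00 × 10⁵ L mol⁻¹ s⁻¹)
    substrate + target → side product (k = 0.0680 L mol⁻¹ min⁻¹)
    2 first chain carrier → ended chains (k = 8.00 × 10⁷ L mol⁻¹ s⁻¹)
    reagent + first chain carrier ⇌ target + second chain carrier (K = 0.960, k = 1.90 × 10⁵ L mol⁻¹ min⁻¹)
    substrate + second chain carrier → by-product + first chain carrier (k = 98000 L mol⁻¹ min⁻¹)
    target → over-reaction product (k = 0.0300 min⁻¹)

**Same g.** Autumn keeps 4.0 % substrate, not my 19.3 %, so the match on side product is no check. Enter that substrate and the 2.25 % target, and g gives 57.5 % side product against the 54.8 % of autumn. Now take the neighbour of autumn with 0.48 M reagent and the same substrate charge, and keep g. It keeps 31 % substrate and 1.25 % target, and g gives 47.7 % side product. That flask holds 46.0 % side product.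

The data were generated by integration with constants of no real substance, and the scatter is random.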